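Slowness looks no danger to J in this flask: its half-life on the way to J.X, with X as charged, is 0.50 h, shorter than the run of 15 d.

J 0.030 M (fed, over 1.5 h); X 0.0240 M; time 15 d

    J + X → J.X (k1 = 0.955 L mol⁻¹ min⁻¹)
    J + X → Q (k2 = 0.0170 L mol⁻¹ min⁻¹)
    X + J.X → X.J.X (k3 = 0.0207 L mol⁻¹ min⁻¹)
    X.J.X ⇌ L (K4 = 20.0, k4 = 0.00110 min⁻¹)
    X + Q → X.Q (k5 = 0.00511 L mol⁻¹ min⁻¹)

- the reaction counts as stopped when no species that holds the J changes by six tenths of a point or more over the second half of the time
- run time (flask): 15 d

- which holds at 15 d: what has brought the reaction to rest, or that it has not come to rest (forward and back rates have come level / it is still moving / all of J has reacted / X has run out first)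
- part of the J gone at 15 d
- the J.X standing at 15 d, as a percentage of the J charged
- the L standing at 15 d, as a percentage of the J charged

Yet the charges tell another story. Each J that reacts takes one X, whether it becomes J.X or Q, so X is the limiting reagent here. The part of the J that X can carry is the reach, the charge of X as a fraction of the charge of J: 80.0 %. A half-life of 0.50 h beside a charge that leaves 20.0 % of the J without a partner looks like a contradiction, but that half-life holds X as charged, and X falls. What stays frozen is the reach.

This hand reckoning makes one correction, for the X spent a second time on J.X. The rate constant by which J.X takes X is smaller than that by which J takes it, by the ratio 2.17 %. As a rough guess, J.X is taken as level with J on the mean, so that ratio serves as the share of the X spent this way, an estimated loss of 1.73 % of the J charged. J gone is then 78.3 %, and J.X, after the share lost to Q and the loss itself, is 75.2 %. X.J.X and L relax towards each other with a half-life of 0.417 d, shorter than the run, so L is put at 1.65 %, and this reckoning has X stopping the flask with 21.7 % of the J still standing.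

The forecast says X has run out first, with 78.2 % of the J gone (77.5 % to 79 %), J.X at 75 % (73.5 % to 76 %) and L at 1.8 % (1.4 % to 2.2 %), with “small losses to Q and to over-addition of X”. Its L stands above the reckoning here, and its J.X slightly below.

The simulation gives X has run out first, 78.2 % of the J gone, J.X at 75.1 % and L at 1.66 %.

The falling level of X is what stops this flask: 0 % of its X stands at 15.0 d, and the same run without that fall takes the J to 100 % rather than 78.2 %. The reach of 80.0 % stands 1.8 percentage points above the J gone in this flask. In the neighbour charged with 0.0096 M of X, the reach is 32.0 %, and 31.8 % of its J goes.

(The numbers of this flask were set for the occasion; what happens was integrated by code.)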